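Readings and results stem from a simulated flask for substances that don't exist; scatter was added.

The meeting decided to reckon this flask in powers of ten, on the odds of isomer of the product over target, and not on shares.

all flasks: free catalyst 50 mM

| charge | starting material | other conformer | added ligand | remark | time |
|---|---|---|---|---|---|
| grey | 1 M | 1 M | 41 mM | run made earlier |  |
| green | 1 M | 1 M | 92 mM | run made earlier |  |
| flask | 1.0 M | 1.00 M | 61 mM |  | 2.5 min |

| run | time / min | isomer of the product / % | target / % | starting material / % |
|---|---|---|---|---|
| grey | 0.417 | 1.7 | 2.7 | 35.7 |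
| grey | 0.833 | 3.5 | 3.2 | 29.6 |
| grey | 1.33 | 3.8 | 3.7 | 27.8 |
| grey | 1.50 | 4.7 | 3.7 | 27.2 |
| grey | 2.00 | 3.4 | 4.5 | 26.3 |
| grey | 2.50 | 5.3 | 3.8 | 26.1 |
| green | 0.200 | 1.3 | 1.0 | 42.1 |
| green | 0.333 | 1.6 | 1.3 | 38.1 |
| green | 0.500 | 2.0 | 1.1 | 35.4 |
| green | 0.833 | 1.3 | 1.2 | 31.8 |
| green | 1.50 | 2.9 | 3.5 | 28.5 |
| green | 2.50 | 3.4 | 3.5 | 27.1 |

(each reading ± 0.5 percentage points)

1. share of isomer of the product in isomer of the product plus target at 1.5 s
2. share of isomer of the product in isomer of the product plus target at 2.5 min



The forecast was tabled first: 52% (range 32% to 72%) at 1.5 s and 50% (range 43% to 57%) at 2.5 min, with the caution “Early ratios are noisy”.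

I argued for a reckoning of my own, assuming that target comes from starting material, isomer from other conformer, and both through one catalyst form. The odds then equal s·ρ, where ρ is other conformer over starting material and s is the selectivity factor, the odds at equal amounts of the two conformers.

The last two readings of both runs pool to odds of 0.980, a logarithm of −0.00860. The last grey reading, by difference, gives ρ = 2.48. I assumed that product forms on average midway in log ρ, at 0.197, so the selectivity factor s, the odds per unit ρ, reads 0.622.

The time 1.5 s is far shorter than the 0.333 min by which green's starting material stood at 38.1%, so ρ is still about its charged value of one. I therefore committed to 38.3% at 1.5 s, against the forecast's 52%, and to 49.5% at 2.5 min.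

The flask gives 41.3% at 1.5 s and 53.7% at 2.5 min.

    starting material ⇌ other conformer (K = 2.40, k = 0.0250 /s)
    starting material + free catalyst → free catalyst + target (k = 0.110 /M/s)
    free catalyst + other conformer → free catalyst + isomer of the product (k = 0.0760 /M/s)
    free catalyst + added ligand ⇌ idle complex (K = 50.0 /M, k = 9.20 /M/s)
    free catalyst + other conformer → spent catalyst (k = 0.0360 /M/s)

In the flask, isomer and target stand level at 2.79% each after 0.867 min. At 2.50 min the flask holds ρ = 2.39, so s puts the odds of what forms at that moment at 1.49. The neighbour flask, the same recipe with 0.40 M of starting material, starts at ρ = 2.50, so s puts its share at 1.5 s at 60.9%; that neighbour flask gives 63.3%.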